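**Retrosynthetic overview**
1. The maleic anhydride is the only ring and is closed last. The target comes from CO2 loss from a 2-alkyl-3-(carboxymethyl)maleic anhydride, the same anhydride-then-decarboxylation order as in the fungal alkylcitrate pathway.
2. That anhydride comes from an ω-hydroxyalkyl-aconitic acid (a dehydrated alkylcitrate). Ac2O closes the ring and installs the acetate in the same operation.
3. The alkylaconitate comes from forming the Cα(fatty acyl)–C2(oxaloacetate) bond. The nucleophile is the enolate of 16-hexadecanolide, an acyl-CoA surrogate whose own ester oxygen protects the ω-OH. The electrophile is DMAD, which is oxaloacetate at the already dehydrated oxidation level.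
4. Ring order: the macrolactone is opened first, then the anhydride is formed. There is no other ring.

Assumption: the target (C21H34O5) has no stereocentre and its ring fixes the alkene geometry, so no enantiocontrol is needed. Stereocentres in intermediates are racemic and transient.

**Route**

Step 1
Reactants: 1 16-hexadecanolide (oxacycloheptadecan-2-one); 2 dimethyl acetylenedicarboxylate (DMAD)
Product: 5 dimethyl (E)-2-(2-oxooxacycloheptadecan-3-yl)but-2-enedioate (racemic at C3), via lithium enolate of hexadecanolide 3 (not isolated), via lithium dienolate of the adduct 4 (not isolated)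
Conditions: LDA (commercial 2.0 M, 1.05 equiv), THF, −78 °C, 45 min; 2 (1.05 equiv), −78 → −40 °C, 1 h; AcOH, −78 °C
Reagents that add atoms: none
Why: Michael (conjugate) addition of a kinetic lithium lactone enolate to the doubly activated alkyne gives a vinyl anion that, with iPr2NH as proton shuttle, collapses at once to the stabilised glutaconate-type anion 4, so one equivalent of base suffices and further addition is slowed until the quench; the C3 stereocentre is racemic and erased in step 3, and any Z or 2-ene isomers of 5 converge later.

Step 2
Reactants: 5 dimethyl (E)-2-(2-oxooxacycloheptadecan-3-yl)but-2-enedioate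
Product: 7 (E)-17-hydroxyheptadec-1-ene-1,2,3-tricarboxylic acid (racemic at C3), via tripotassium tricarboxylate 6 (not isolated)
Conditions: KOH (8 equiv), MeOH–H2O 3:1, reflux, 12 h; 2 M HCl, 0 °C, pH 1
Reagents that add atoms: potassium hydroxide, [K+].[OH-]
Why: Exhaustive saponification (BAc2) of both methyl esters and the macrolactone frees the three carboxyl groups and the ω-hydroxyl in one operation, the carbanionic or polyanionic state of the substrate protects the alkene from hydroxide addition, and no lasting stereocentre is set.

Step 3
Reactants: 7 (E)-17-hydroxyheptadec-1-ene-1,2,3-tricarboxylic acid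
Product: 10 Aspergillus acid E [14-(4-methyl-2,5-dioxo-2,5-dihydrofuran-3-yl)tetradecyl acetate], via carboxymethylmaleic anhydride acetate 8 (not isolated), via methylenesuccinic anhydride acetate 9 (not isolated)
Conditions: Ac2O (4 equiv), AcOH, reflux, 2 h; distil off volatiles; neat, 175 °C, N2, 45 min
Reagents that add atoms: acetic anhydride, CC(=O)OC(C)=O
Why: Proposed new method: Ac2O acetylates the primary alcohol and closes a five-membered anhydride, the doubly activated C3–H (α to a carbonyl and allylic to the unsaturated acid) then shifts so that the alkene settles in the ring as the thermodynamically favoured tetrasubstituted maleic anhydride 8, in which the fatty carboxyl is locked and only the CH2CO2H is free, this β,γ-unsaturated (vinylogous β-keto) acid loses CO2 through a six-membered retro-ene transition state to 9, and 9 tautomerises to 10 as alkyl(methylene)succinic anhydrides do in hot Ac2O or AcOH; the closest known reaction type is the thermal dehydration–decarboxylation of citric or aconitic acid to itaconic/citraconic anhydride and of hexadecylcitric (agaric) acid to hexadecyl(methyl)maleic anhydride, and all transient stereocentres vanish in the achiral product.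

**Compound list**
1 | 16-hexadecanolide (oxacycloheptadecan-2-one) | O=C1CCCCCCCCCCCCCCCO1 | starting material
2 | dimethyl acetylenedicarboxylate (dimethyl but-2-ynedioate) | COC(=O)C#CC(=O)OC | starting material
3 | lithium enolate of hexadecanolide (enolate geometry inconsequential) | [Li+].[O-]C1=CCCCCCCCCCCCCCCO1 | intermediate
4 | lithium dienolate (delocalised glutaconate-type anion) of the Michael adduct, one resonance form drawn | [Li+].[O-]C(OC)=CC(C(=O)OC)=C1CCCCCCCCCCCCCCOC1=O | intermediate
5 | dimethyl (E)-2-(2-oxooxacycloheptadecan-3-yl)but-2-enedioate, racemic at lactone C3 | COC(=O)/C=C(/C(=O)OC)C1CCCCCCCCCCCCCCOC1=O | intermediate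
6 | tripotassium (E)-17-hydroxyheptadec-1-ene-1,2,3-tricarboxylate, racemic | [K+].[K+].[K+].[O-]C(=O)/C=C(/C([O-])=O)C(CCCCCCCCCCCCCCO)C([O-])=O | intermediate
7 | (E)-17-hydroxyheptadec-1-ene-1,2,3-tricarboxylic acid, racemic at C3 | OC(=O)/C=C(/C(O)=O)C(CCCCCCCCCCCCCCO)C(O)=O | intermediate
8 | 2-[4-(14-acetoxytetradecyl)-2,5-dioxo-2,5-dihydrofuran-3-yl]acetic acid | CC(=O)OCCCCCCCCCCCCCCC1=C(CC(O)=O)C(=O)OC1=O | intermediate
9 | 14-(4-methylidene-2,5-dioxooxolan-3-yl)tetradecyl acetate, racemic | CC(=O)OCCCCCCCCCCCCCCC1C(=C)C(=O)OC1=O | intermediate
10 | Aspergillus acid E, 14-(4-methyl-2,5-dioxo-2,5-dihydrofuran-3-yl)tetradecyl acetate (achiral) | CC(=O)OCCCCCCCCCCCCCCC1=C(C)C(=O)OC1=O | target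

**Total step count:** 3. **Longest linear sequence:** 3 (1 → 5 → 7 → 10).

**Steps most likely to fail, with fallbacks**

Highest risk, step 3. The carboxyl derived from the fatty acid could be lost from a trisubstituted anhydride tautomer. The transient exo-methylene species could also oligomerise.

The fallback moves the decarboxylation to the ester stage and sets out from 5. Krapcho conditions (LiCl, wet DMSO, 150 °C) dealkylate only methyl esters. They can expel CO2 only from the 2-ene tautomer that carries CH2CO2Me. The fatty carboxyl is tied up in the macrolactone and cannot be lost.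

This gives methyl 2-(2-oxooxacycloheptadecan-3-yl)prop-2-enoate F1. Saponification (KOH, aq. MeOH, then HCl) gives 2-(14-hydroxytetradecyl)-3-methylidenebutanedioic acid F2. Refluxing Ac2O acetylates and closes F2, coming back to the route at 9, which tautomerises to 10 in the same pot.

Second, step 1. DMAD may oligomerise, suffer 1,2-attack, or take up a second equivalent of anion.

The fallback sets out from 3 and replaces the C4 alkyne by the C3 keto ester methyl pyruvate in an aldol addition at −78 °C. This gives methyl 2-hydroxy-2-(2-oxooxacycloheptadecan-3-yl)propanoate F3 as a diastereomer mixture. KOH then HCl gives 2-hydroxy-3-(14-hydroxytetradecyl)-2-methylbutanedioic acid F4.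

Refluxing Ac2O converts F4 into 14-(4-acetoxy-4-methyl-2,5-dioxooxolan-3-yl)tetradecyl acetate F5. F5 loses its tertiary acetate by E1cB elimination and comes back to the route directly at 10, with no decarboxylation needed.

Third, step 2. Compound 5 sits in KOH as its unreactive stabilised anion, so hydrolysis may stall or degrade the material.

The fallback avoids hydrolysis altogether and sets out from 3. Addition to di-tert-butyl acetylenedicarboxylate gives di-tert-butyl (E)-2-(2-oxooxacycloheptadecan-3-yl)but-2-enedioate F6. TFA/CH2Cl2 gives (E)-2-(2-oxooxacycloheptadecan-3-yl)but-2-enedioic acid F7.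

In hot AcOH/Ac2O the central carboxyl opens the neighbouring lactone by intramolecular acyl transfer, the behaviour of dialkylmaleic monoesters. This releases 2-[4-(14-hydroxytetradecyl)-2,5-dioxo-2,5-dihydrofuran-3-yl]acetic acid F8. Ac2O caps F8 irreversibly, coming back to the route at 8.

**Further compounds**
F1 | step 3 | methyl 2-(2-oxooxacycloheptadecan-3-yl)prop-2-enoate (racemic) | COC(=O)C(=C)C1CCCCCCCCCCCCCCOC1=O
F2 | step 3 | 2-(14-hydroxytetradecyl)-3-methylidenebutanedioic acid (racemic) | OC(=O)C(=C)C(CCCCCCCCCCCCCCO)C(O)=O
F3 | step 1 | methyl 2-hydroxy-2-(2-oxooxacycloheptadecan-3-yl)propanoate (racemic diastereomer mixture) | COC(=O)C(C)(O)C1CCCCCCCCCCCCCCOC1=O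
F4 | step 1 | 2-hydroxy-3-(14-hydroxytetradecyl)-2-methylbutanedioic acid (racemic diastereomer mixture) | OC(=O)C(C)(O)C(CCCCCCCCCCCCCCO)C(O)=O
F5 | step 1 | 14-(4-acetoxy-4-methyl-2,5-dioxooxolan-3-yl)tetradecyl acetate (racemic diastereomer mixture) | CC(=O)OCCCCCCCCCCCCCCC1C(=O)OC(=O)C1(C)OC(C)=O
F6 | step 2 | di-tert-butyl (E)-2-(2-oxooxacycloheptadecan-3-yl)but-2-enedioate (racemic) | CC(C)(C)OC(=O)/C=C(/C(=O)OC(C)(C)C)C1CCCCCCCCCCCCCCOC1=O
F7 | step 2 | (E)-2-(2-oxooxacycloheptadecan-3-yl)but-2-enedioic acid (racemic) | OC(=O)/C=C(/C(O)=O)C1CCCCCCCCCCCCCCOC1=O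
F8 | step 2 | 2-[4-(14-hydroxytetradecyl)-2,5-dioxo-2,5-dihydrofuran-3-yl]acetic acid | OCCCCCCCCCCCCCCC1=C(CC(O)=O)C(=O)OC1=O
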